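**Retrosynthetic overview**
1. Target 20 ⇐ ketone 19 (methylenation last) ⇐ tertiary chloride/secondary bromide 18 by 1,2-interchange of the two ring B halogens ⇐ alkene 15 via epoxide 16 and bromohydrin 17.
2. Alkene 15 ⇐ spiro enedione 12 (1,4-reduction, enol triflate, methyl coupling).
3. 12 ⇐ intramolecular aldol condensation of 11 ⇐ intermolecular Michael addition of formyl ketone 9 to methyl vinyl ketone 10 (key C–C bond; sets the quaternary spiro centre).
4. 9 ⇐ β-keto ester 7 ⇐ bromonium-terminated carbocyclisation of enantioenriched bromochloride 6 ⇐ prenol 1 + methyl acetoacetate 3.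
5. Ring order: ring A first (step 3), ring B second (steps 6–7); ring B halogens next, exocyclic methylene last.

Assumption: the (S)-configured Schiff-base ligand gives the 2S bromochloride in step 1; if the sense of induction is the opposite, its (R)-antipode is used.

Locants in steps 8–13 use spiro[5.5]undecane numbering: C1 = ring A carbonyl, C4 = CHBr, C5 = CMe2, C6 = spiro carbon, C8 and C9 = the ring B carbons that become CHCl and C(Me)Br.

**Step 1**
Reactants: 1 3-methylbut-2-en-1-ol (prenol)
Product: 2 (2S)-2-bromo-3-chloro-3-methylbutan-1-ol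
Conditions: NBS (1.05 equiv), ClTi(OiPr)3 (1.1 equiv), (S)-2-[(3,5-di-tert-butyl-2-hydroxybenzylidene)amino]-3,3-dimethyl-1,1-diphenylbutan-1-ol (20 mol%), hexanes, −20 °C
Reagents that add atoms: N-bromosuccinimide, O=C1CCC(=O)N1Br; chlorotitanium triisopropoxide, CC(C)O[Ti](Cl)(OC(C)C)OC(C)C
Why: Catalytic enantioselective bromochlorination of an allylic alcohol (anti addition): the chiral titanium alkoxide fixes the face of bromonium formation and delivers chloride to the distal tertiary carbon (Markovnikov), setting the 2S C–Br centre that becomes the ring A CHBr carbon.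

**Step 2**
Reactants: 2 (2S)-2-bromo-3-chloro-3-methylbutan-1-ol; 3 methyl acetoacetate
Product: 6 methyl (6S)-6-bromo-7-chloro-7-methyl-3-oxooctanoate, via alkyl triflate 4 (not isolated), via acetoacetate dianion 5 (not isolated)
Conditions: (a) 2, Tf2O, 2,6-lutidine, CH2Cl2, −78 °C; (b) 3, LiN(i-Pr)2 (2.1 equiv), THF, 0 °C, then crude 4, −78 to −40 °C; AcOH quench
Reagents that add atoms: none
Why: Alkylation of the acetoacetate dianion at its terminal carbon (Weiler dianion alkylation) by SN2 at the primary triflate at low temperature, which should outrun E2; the stereocentre is not touched.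

**Step 3**
Reactants: 6 methyl (6S)-6-bromo-7-chloro-7-methyl-3-oxooctanoate
Product: 7 methyl (3S)-3-bromo-2,2-dimethyl-6-oxocyclohexane-1-carboxylate (C1 epimers and enol)
Conditions: SnCl4 (2.2 equiv), CH2Cl2, −78 to −20 °C; aq. NaHCO3
Reagents that add atoms: none
Why: Lewis-acid ionisation of the tertiary chloride is assisted by the anti bromine (bromonium ion), and 6-endo C-cyclisation of the tin-chelated β-keto ester enol onto the tertiary carbon closes ring A (bromonium-terminated cation–enol carbocyclisation); the C–Br bond at the stereocentre is never broken and no alkene is present to shuttle bromonium, so 3S is retained.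

**Step 4**
Reactants: 7 methyl (3S)-3-bromo-2,2-dimethyl-6-oxocyclohexane-1-carboxylate
Product: 8 [(3S)-3-bromo-6-hydroxy-2,2-dimethylcyclohexyl]methanol (diastereomer mixture at C1 and C6)
Conditions: i-Bu2AlH (5 equiv), CH2Cl2, −78 to 0 °C; aq. potassium sodium tartrate
Reagents that add atoms: none
Why: Exhaustive hydride reduction of ketone and ester by i-Bu2AlH, which leaves the secondary alkyl bromide alone; the new carbinol centres do not matter because both are oxidised in step 5.

**Step 5**
Reactants: 8 [(3S)-3-bromo-6-hydroxy-2,2-dimethylcyclohexyl]methanol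
Product: 9 (3S)-3-bromo-2,2-dimethyl-6-oxocyclohexane-1-carbaldehyde (present mainly as the hydroxymethylene enol)
Conditions: (COCl)2 (3 equiv), DMSO (6 equiv), CH2Cl2, −78 °C; Et3N (10 equiv), −78 to 0 °C
Reagents that add atoms: none
Why: Double Swern oxidation of the primary and secondary alcohols gives the 2-formyl ketone, which is stabilised as its hydrogen-bonded enol.

**Step 6 (key step)**
Reactants: 9 (3S)-3-bromo-2,2-dimethyl-6-oxocyclohexane-1-carbaldehyde; 10 but-3-en-2-one (methyl vinyl ketone)
Product: 11 (1R,3S)-3-bromo-2,2-dimethyl-6-oxo-1-(3-oxobutyl)cyclohexane-1-carbaldehyde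
Conditions: 10 (1.5 equiv), Et3N (0.2 equiv), THF, 0 to 23 °C
Reagents that add atoms: none
Why: Intermolecular Michael addition of the amine-generated enolate of the 1,3-dicarbonyl to the enone forms the quaternary spiro carbon next to the gem-dimethyl carbon; the enone approaches axially on the face anti to the pseudo-axial C2 methyl of the half-chair with equatorial bromine, so the new chain ends up trans to bromine (1R).

**Step 7**
Reactants: 11 (1R,3S)-3-bromo-2,2-dimethyl-6-oxo-1-(3-oxobutyl)cyclohexane-1-carbaldehyde
Product: 12 (4S,6S)-4-bromo-5,5-dimethylspiro[5.5]undec-7-ene-1,9-dione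
Conditions: pyrrolidine (0.3 equiv), AcOH (0.3 equiv), benzene, 60 °C
Reagents that add atoms: none
Why: Amine-catalysed intramolecular aldol condensation (second half of a Robinson-type spiroannulation): the methyl ketone enamine attacks the non-enolisable aldehyde faster than the hindered ring ketone and dehydration gives the ring B cyclohexenone; the quaternary centre cannot epimerise.

**Step 8**
Reactants: 12 (4S,6S)-4-bromo-5,5-dimethylspiro[5.5]undec-7-ene-1,9-dione
Product: 14 (4S,6S)-4-bromo-5,5-dimethyl-1-oxospiro[5.5]undec-8-en-9-yl trifluoromethanesulfonate, via silyl enol ether 13 (not isolated)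
Conditions: RhCl(PPh3)3 (1 mol%), Et3SiH (1.2 equiv), benzene, 50 °C; evaporate; CsF (2 equiv), PhNTf2 (1.2 equiv), DME, 23 °C; aq. NH4Cl
Reagents that add atoms: N-phenylbis(trifluoromethanesulfonimide), O=S(=O)(N(c1ccccc1)S(=O)(=O)C(F)(F)F)C(F)(F)F
Why: Rhodium-catalysed 1,4-hydrosilylation of the enone (the hindered C1 ketone reacts far more slowly) fixes the enolate regiochemistry as the silyl enol ether, and fluoride-mediated desilylation with O-triflation gives the vinyl triflate with the double bond at C8–C9, which keeps the two arms of ring B different.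

**Step 9**
Reactants: 14 (4S,6S)-4-bromo-5,5-dimethyl-1-oxospiro[5.5]undec-8-en-9-yl trifluoromethanesulfonate
Product: 15 (4S,6S)-4-bromo-5,5,9-trimethylspiro[5.5]undec-8-en-1-one
Conditions: Pd(PPh3)4 (5 mol%), SnMe4 (2 equiv), LiCl (3 equiv), THF, 65 °C
Reagents that add atoms: tetramethylstannane, C[Sn](C)(C)C
Why: Stille coupling (oxidative addition of zerovalent palladium to the vinyl triflate, methyl transfer from tin, reductive elimination) gives the trisubstituted alkene with the double bond fixed at C8–C9; ketone and secondary alkyl bromide are inert.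

**Step 10**
Reactants: 15 (4S,6S)-4-bromo-5,5,9-trimethylspiro[5.5]undec-8-en-1-one
Product: 16 (4S,6S,8R,9S)-4-bromo-8,9-epoxy-5,5,9-trimethylspiro[5.5]undecan-1-one
Conditions: mCPBA (1.1 equiv), NaHCO3, CH2Cl2, 0 °C
Reagents that add atoms: 3-chloroperoxybenzoic acid, OOC(=O)c1cccc(Cl)c1
Why: Prilezhaev epoxidation of the only alkene from the ring B face anti to the C1 carbonyl carbon (which sits axial on ring B and shields the other face), placing oxygen syn to C5 (8R,9S).

**Step 11**
Reactants: 16 (4S,6S,8R,9S)-4-bromo-8,9-epoxy-5,5,9-trimethylspiro[5.5]undecan-1-one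
Product: 17 (4S,6S,8S,9S)-4,8-dibromo-9-hydroxy-5,5,9-trimethylspiro[5.5]undecan-1-one
Conditions: LiBr (3 equiv), AcOH (3 equiv), THF, 23 °C
Reagents that add atoms: lithium bromide, [Li+].[Br-]
Why: Acid-assisted SN2 opening of the epoxide by bromide at the secondary carbon C8 in the trans-diaxial (Fürst–Plattner) mode with inversion, giving axial C8–Br (8S) and the axial tertiary alcohol (9S).

**Step 12**
Reactants: 17 (4S,6S,8S,9S)-4,8-dibromo-9-hydroxy-5,5,9-trimethylspiro[5.5]undecan-1-one
Product: 18 (4S,6S,8S,9S)-4,8-dibromo-9-chloro-5,5,9-trimethylspiro[5.5]undecan-1-one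
Conditions: anhydrous HCl (saturated solution), CH2Cl2, −20 to 0 °C
Reagents that add atoms: hydrogen chloride, Cl
Why: SN1-type substitution of the tertiary alcohol with neighbouring-group participation: the antiperiplanar C8 bromine bridges to a bromonium ion that chloride opens at the tertiary carbon from the face the water left, so C9 is substituted with retention (9S) and C8 is unchanged.

**Step 13**
Reactants: 18 (4S,6S,8S,9S)-4,8-dibromo-9-chloro-5,5,9-trimethylspiro[5.5]undecan-1-one
Product: 19 (4S,6S,8R,9R)-4,9-dibromo-8-chloro-5,5,9-trimethylspiro[5.5]undecan-1-one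
Conditions: MeCN, 60 °C, sealed tube, dark, 24–48 h; chromatographic separation and recycling of recovered 18
Reagents that add atoms: none
Why: Thermal dyotropic 1,2-interchange of the trans-diaxial vicinal halogens (Barton-type diaxial-to-diequatorial rearrangement through a bromonium–chloride ion pair): bromine shifts from C8 to C9 and chlorine from C9 to C8, each on its own face, so both centres invert to 8R,9R; the expected driving force is loss of the 1,3-diaxial clash between the C8 bromine and the axial C1 carbon, helped by the polar solvent.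

**Step 14**
Reactants: 19 (4S,6S,8R,9R)-4,9-dibromo-8-chloro-5,5,9-trimethylspiro[5.5]undecan-1-one
Product: 20 (2S,6R,8R,9R)-2,9-dibromo-8-chloro-1,1,9-trimethyl-5-methylidenespiro[5.5]undecane
Conditions: Cp2Ti(μ-Cl)(μ-CH2)AlMe2 (Tebbe reagent, 1.5 equiv), pyridine (cat.), THF/toluene, −40 to 0 °C; sodium sulfate decahydrate quench
Reagents that add atoms: Tebbe reagent, C[Al-](C)(Cl)C[Ti+](C1C=CC=C1)C1C=CC=C1
Why: Tebbe methylenation (titanium methylidene [2+2] with the carbonyl, then cycloreversion) converts the hindered ketone to the exocyclic methylene without base, leaving the four stereocentres and the three C–halogen bonds untouched (the spiro descriptor changes from S to R only because the priorities change).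

**Compound list**
1 | 3-methylbut-2-en-1-ol (prenol) | CC(C)=CCO | starting material
2 | (2S)-2-bromo-3-chloro-3-methylbutan-1-ol | OC[C@H](Br)C(C)(C)Cl | intermediate
3 | methyl acetoacetate (methyl 3-oxobutanoate) | COC(=O)CC(C)=O | starting material
4 | (2S)-2-bromo-3-chloro-3-methylbutyl trifluoromethanesulfonate | O=S(=O)(OC[C@H](Br)C(C)(C)Cl)C(F)(F)F | intermediate
5 | dilithium dianion (dienolate) of methyl acetoacetate | [Li+].[Li+].COC([O-])=CC(=C)[O-] | intermediate
6 | methyl (6S)-6-bromo-7-chloro-7-methyl-3-oxooctanoate | COC(=O)CC(=O)CC[C@H](Br)C(C)(C)Cl | intermediate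
7 | methyl (3S)-3-bromo-2,2-dimethyl-6-oxocyclohexane-1-carboxylate (C1 epimers) | COC(=O)C1C(=O)CC[C@H](Br)C1(C)C | intermediate
8 | [(3S)-3-bromo-6-hydroxy-2,2-dimethylcyclohexyl]methanol (diastereomer mixture) | OCC1C(O)CC[C@H](Br)C1(C)C | intermediate
9 | (3S)-3-bromo-2,2-dimethyl-6-oxocyclohexane-1-carbaldehyde (keto form drawn; mainly enol) | O=CC1C(=O)CC[C@H](Br)C1(C)C | intermediate
10 | but-3-en-2-one (methyl vinyl ketone) | CC(=O)C=C | starting material
11 | (1R,3S)-3-bromo-2,2-dimethyl-6-oxo-1-(3-oxobutyl)cyclohexane-1-carbaldehyde | O=C1CC[C@H](Br)C(C)(C)[C@@]1(C=O)CCC(C)=O | intermediate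
12 | (4S,6S)-4-bromo-5,5-dimethylspiro[5.5]undec-7-ene-1,9-dione | O=C1CC[C@H](Br)C(C)(C)[C@@]12CCC(=O)C=C2 | intermediate
13 | (4S,6S)-4-bromo-5,5-dimethyl-9-(triethylsilyloxy)spiro[5.5]undec-8-en-1-one | O=C1CC[C@H](Br)C(C)(C)[C@@]12CCC(O[Si](CC)(CC)CC)=CC2 | intermediate
14 | (4S,6S)-4-bromo-5,5-dimethyl-1-oxospiro[5.5]undec-8-en-9-yl trifluoromethanesulfonate | O=C1CC[C@H](Br)C(C)(C)[C@@]12CCC(OS(=O)(=O)C(F)(F)F)=CC2 | intermediate
15 | (4S,6S)-4-bromo-5,5,9-trimethylspiro[5.5]undec-8-en-1-one | O=C1CC[C@H](Br)C(C)(C)[C@@]12CCC(C)=CC2 | intermediate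
16 | (4S,6S,8R,9S)-4-bromo-8,9-epoxy-5,5,9-trimethylspiro[5.5]undecan-1-one (oxirane oxygen syn to C5) | O=C1CC[C@H](Br)C(C)(C)[C@@]12CC[C@]3(C)O[C@@H]3C2 | intermediate
17 | (4S,6S,8S,9S)-4,8-dibromo-9-hydroxy-5,5,9-trimethylspiro[5.5]undecan-1-one | O=C1CC[C@H](Br)C(C)(C)[C@@]12CC[C@](C)(O)[C@@H](Br)C2 | intermediate
18 | (4S,6S,8S,9S)-4,8-dibromo-9-chloro-5,5,9-trimethylspiro[5.5]undecan-1-one | O=C1CC[C@H](Br)C(C)(C)[C@@]12CC[C@](C)(Cl)[C@@H](Br)C2 | intermediate
19 | (4S,6S,8R,9R)-4,9-dibromo-8-chloro-5,5,9-trimethylspiro[5.5]undecan-1-one | O=C1CC[C@H](Br)C(C)(C)[C@@]12CC[C@@](C)(Br)[C@H](Cl)C2 | intermediate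
20 | (2S,6R,8R,9R)-2,9-dibromo-8-chloro-1,1,9-trimethyl-5-methylidenespiro[5.5]undecane | C=C1CC[C@H](Br)C(C)(C)[C@@]12CC[C@@](C)(Br)[C@H](Cl)C2 | target

**Step count and risks**
Total step count: 14. Longest linear sequence: 14 steps (1 → 20); 3 and 10 are bought.

The three steps most likely to fail:

Step 13 (halogen interchange 18 → 19). This is the least certain step. Ring B prefers the chair with C1 axial, so every trans-diaxial addition or opening puts the C9 substituent on the wrong face for the target; 19 is therefore reached only as the rearranged, diequatorial partner of 18. The position of that equilibrium is not known for this ring system and may be close to 1:1, and ionisation can also lead to elimination. The fallback sets out from 15 and comes back at 19. Chlorohydroxylation of 15 with N-chlorosuccinimide in aqueous acetone (electrophilic chlorine to the ring B face anti to C1, water anti at the tertiary carbon) would give the trans chlorohydrin (4S,6S,8R,9R)-4-bromo-8-chloro-9-hydroxy-5,5,9-trimethylspiro[5.5]undecan-1-one F1. Anhydrous HBr in CH2Cl2 at −40 °C would then exchange the tertiary hydroxyl for bromide through the chlorine-bridged cation with retention to give 19. The C9 epimer is the likely by-product and would have to be separated.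

Step 6 (Michael addition 9 + 10 → 11). The donor carbon is flanked by a quaternary carbon, the adduct can deformylate, and the enolate could displace the ring bromide to form a cyclopropane; the diastereoselectivity also rests on a conformational argument. The fallback sets out from 7 and comes back at 11. Michael addition of the β-keto ester 7 itself to 10 under FeCl3·6H2O catalysis (no free enolate) gives methyl (1S,3S)-3-bromo-2,2-dimethyl-6-oxo-1-(3-oxobutyl)cyclohexane-1-carboxylate F2. Exhaustive i-Bu2AlH reduction gives (4S)-4-bromo-2-(3-hydroxybutyl)-2-(hydroxymethyl)-3,3-dimethylcyclohexan-1-ol F3 (carbinol epimers), and Swern oxidation of all three carbinols returns 11.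

Step 2 (dianion alkylation with triflate 4). The strongly basic dianion may eliminate the β-bromo triflate or attack bromine instead of carbon. The fallback sets out from 4 and comes back at 6. Copper-catalysed coupling of 4 with allylmagnesium bromide (copper iodide CuI 10 mol%, THF, −78 °C) gives (5S)-5-bromo-6-chloro-6-methylhept-1-ene F4. Ozonolysis with Me2S work-up gives (4S)-4-bromo-5-chloro-5-methylhexanal F5, and Roskamp homologation with methyl diazoacetate and SnCl2 (cat.) in CH2Cl2 gives β-keto ester 6.

**Further compounds**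
F1 | step 13 | (4S,6S,8R,9R)-4-bromo-8-chloro-9-hydroxy-5,5,9-trimethylspiro[5.5]undecan-1-one | O=C1CC[C@H](Br)C(C)(C)[C@@]12CC[C@@](C)(O)[C@H](Cl)C2
F2 | step 6 | methyl (1S,3S)-3-bromo-2,2-dimethyl-6-oxo-1-(3-oxobutyl)cyclohexane-1-carboxylate | O=C1CC[C@H](Br)C(C)(C)[C@@]1(C(=O)OC)CCC(C)=O
F3 | step 6 | (4S)-4-bromo-2-(3-hydroxybutyl)-2-(hydroxymethyl)-3,3-dimethylcyclohexan-1-ol (C2 as in 11; carbinol epimers) | OC1CC[C@H](Br)C(C)(C)[C@@]1(CO)CCC(C)O
F4 | step 2 | (5S)-5-bromo-6-chloro-6-methylhept-1-ene | C=CCC[C@H](Br)C(C)(C)Cl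
F5 | step 2 | (4S)-4-bromo-5-chloro-5-methylhexanal | O=CCC[C@H](Br)C(C)(C)Cl
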